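Labdane numbering is used. Everything rests on removing C7 from ring B. C7 is the only ring-B atom that bears nothing but hydrogen, and it lies between C6, which can migrate as a vinylic carbon, and C8, which can be a carbonyl carbon. Ring B (C5–C10) thus comes from the five-membered ring C5–C6–C8–C9–C10 of an enantioenriched hydrindenone. In one operation the key step inserts C7 as a β-oxido carbenoid, enlarges the ring by a 1,2-vinyl shift and, after equilibration, sets C5 trans to the C10 methyl group. Its precursor is a bicyclic cyclopentenol bearing a CHBr2 group. The C8 ketone then directs C9 allylation, C17 homologation and C6 oxygenation.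

Key step: step 6

Assumption: the (R)-configured ligand is taken to give (R)-4, by analogy with the sense of induction known for related 2-alkylcyclohexanone enol carbonates; if the sense were opposite, the (S)-ligand would be used.

Step 1
Reactants: 1 2,2,6-trimethylcyclohexanone; 2 allyl chloroformate
Product: 3 allyl 2,6,6-trimethylcyclohex-1-en-1-yl carbonate
Conditions: LiN(SiMe3)2, THF, 0 °C; then 2, −78 °C
Reagents that add atoms: allyl chloroformate, C=CCOC(=O)Cl
Why: O-acylation of a lithium enolate (enol carbonate formation): the ketone can enolise only toward its methine carbon, and the hard chloroformate reacts at the oxygen of the tetrasubstituted enolate.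

Step 2
Reactants: 3 allyl 2,6,6-trimethylcyclohex-1-en-1-yl carbonate
Product: 4 (R)-2-allyl-2,6,6-trimethylcyclohexan-1-one
Conditions: Pd2(dba)3 (2.5 mol%), (R)-t-BuPHOX (6 mol%), THF, 25 °C
Reagents that add atoms: none
Why: Decarboxylative asymmetric allylic alkylation (Tsuji type): zerovalent palladium ionises the allyl carbonate, CO2 is lost, and the ligand-bound allylpalladium enolate couples at carbon on one enantiotopic face, which sets the quaternary centre C10 as R.

Step 3
Reactants: 4 (R)-2-allyl-2,6,6-trimethylcyclohexan-1-one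
Product: 5 (R)-2,2,6-trimethyl-6-(2-oxopropyl)cyclohexan-1-one
Conditions: PdCl2 (10 mol%), Cu(OAc)2·H2O (25 mol%), O2 (1 atm), DMA/H2O, 25 °C
Reagents that add atoms: water, O
Why: Tsuji–Wacker oxidation: divalent palladium activates the terminal alkene for Markovnikov attack of water to give the methyl ketone, while the hindered ring ketone is a spectator.

Step 4
Reactants: 5 (R)-2,2,6-trimethyl-6-(2-oxopropyl)cyclohexan-1-one
Product: 6 (R)-4,4,7a-trimethyl-1,4,5,6,7,7a-hexahydro-2H-inden-2-one
Conditions: KOH, xylenes, 110 °C, Dean–Stark trap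
Reagents that add atoms: none
Why: Intramolecular aldol condensation: the ring ketone C5 cannot enolise, so the methyl group (future C6) of the side-chain ketone attacks it, and loss of water gives the conjugated cyclopentenone without touching C10.

Step 5
Reactants: 6 (R)-4,4,7a-trimethyl-1,4,5,6,7,7a-hexahydro-2H-inden-2-one; 7 dibromomethane
Product: 8 (7aR)-2-(dibromomethyl)-4,4,7a-trimethyl-2,4,5,6,7,7a-hexahydro-1H-inden-2-ol (both epimers at the carbinol carbon C8)
Conditions: 7 (1.5 equiv), lithium 2,2,6,6-tetramethylpiperidide, THF, −78 °C; then H2O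
Reagents that add atoms: dibromomethane, BrCBr
Why: 1,2-addition of dibromomethyllithium made in the presence of the ketone: the hard carbanion adds to C8 because the β-carbon C5 is fully substituted, and the configuration of the new carbinol carbon is of no account since it becomes sp2 again in step 6.

Step 6
Reactants: 8 (7aR)-2-(dibromomethyl)-4,4,7a-trimethyl-2,4,5,6,7,7a-hexahydro-1H-inden-2-ol
Product: 12 (4aS,8aR)-5,5,8a-trimethyl-4a,5,6,7,8,8a-hexahydronaphthalen-2(1H)-one, via β-oxido carbenoid 9 (not isolated), via lithium dienolate 10 (not isolated), via β,γ-enone 11 (not isolated)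
Conditions: n-BuLi (2.2 equiv), THF, −78 to 0 °C; then MeOH, NaOMe (cat.), 25 °C
Reagents that add atoms: none
Why: n-BuLi deprotonates the alcohol and exchanges one bromine to give the β-oxido carbenoid 9, in which the alkoxide pushes the vinylic carbon C6 from C8 onto the carbenoid carbon (the new C7) as LiBr leaves, so that the lithium dienolate 10 of the enlarged ring is released. The closest known reaction type is the one-carbon ring enlargement of cyclic ketones through their dibromomethyllithium adducts, a carbenoid counterpart of the Tiffeneau–Demjanov rearrangement. No ring is closed: the five-membered ring C5–C6–C8–C9–C10 grows to ring B by a 1,2-shift within the bicycle. Methanol protonates 10 at C7 to give 11, and methoxide moves the double bond into conjugation through the same dienolate; this γ-protonation creates C5, whose configuration is under thermodynamic control by C10 in favour of the trans-fused octalone (5α-H, axial 10β-methyl). The step needs migration of C6 rather than C9, which is secured by the higher migratory aptitude of an sp2 carbon that can share its π electrons with the electron-poor carbenoid centre, whereas C9 is a neopentyl-type methylene group.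

Step 7
Reactants: 12 (4aS,8aR)-5,5,8a-trimethyl-4a,5,6,7,8,8a-hexahydronaphthalen-2(1H)-one; 13 allyl bromide
Product: 15 (1R,4aS,8aS)-1-allyl-5,5,8a-trimethyl-4a,5,6,7,8,8a-hexahydronaphthalen-2(1H)-one (14,15,16,17-tetranorlabda-6,12-dien-8-one, 9β-allyl), via 9-epimer 14 (not isolated)
Conditions: LiN(i-Pr)2, THF, −78 °C; 13, −78 to 0 °C; then NaOMe (cat.), MeOH, 25 °C
Reagents that add atoms: allyl bromide, C=CCBr
Why: Kinetic α'-alkylation of a cross-conjugated enolate followed by epimerisation: the enolate takes up allyl bromide at C9 mainly anti to the axial C10 methyl group to give 14, and methoxide then equilibrates this centre next to the ketone to the equatorial 9β-allyl isomer 15 (9α-H).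

Step 8
Reactants: 15 (1R,4aS,8aS)-1-allyl-5,5,8a-trimethyl-4a,5,6,7,8,8a-hexahydronaphthalen-2(1H)-one; 16 (methoxymethyl)triphenylphosphonium chloride
Product: 17 17-methoxy-14,15,16-trinorlabda-6,8(17),12-triene (5α-H, 9α-H; both enol ether geometries)
Conditions: 16, KOt-Bu, THF, 0 to 25 °C
Reagents that add atoms: (methoxymethyl)triphenylphosphonium chloride, COC[P+](c1ccccc1)(c1ccccc1)c1ccccc1.[Cl-]
Why: Wittig olefination with the methoxymethylene ylide: 1,2-attack on the enone carbonyl brings in C17 as a methyl enol ether, both geometries of which serve equally, and any epimerisation at C9 only returns the more stable isomer.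

Step 9
Reactants: 17 17-methoxy-14,15,16-trinorlabda-6,8(17),12-triene
Product: 18 (5S,6S,9R,10R)-6α-hydroxy-14,15,16-trinorlabda-7,12-dien-17-al
Conditions: mCPBA (1.0 equiv), NaHCO3, CH2Cl2/H2O, −20 to 0 °C
Reagents that add atoms: mCPBA, O=C(OO)c1cccc(Cl)c1; water, O
Why: γ-Hydroxylation of a dienol ether with a peracid (vinylogous Rubottom-type oxidation): the electrophilic oxygen attacks the diene terminus C6 from the α face, since the β face is shielded by the axial methyl groups on C4 and C10, and collapse of the enol ether with water gives the enal, which sets C6 as S.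

Step 10
Reactants: 18 (5S,6S,9R,10R)-6α-hydroxy-14,15,16-trinorlabda-7,12-dien-17-al; 19 (R)-2-methylbutanoic acid
Product: 20 (5S,6S,9R,10R)-6α-[(R)-2-methylbutanoyloxy]-14,15,16-trinorlabda-7,12-dien-17-al
Conditions: DCC, DMAP, CH2Cl2, 0 to 25 °C
Reagents that add atoms: (R)-2-methylbutanoic acid, CC[C@@H](C)C(=O)O
Why: Steglich esterification: the carbodiimide activates the acid and DMAP transfers the acyl group to the equatorial 6α-alcohol without touching C6 or the α-centre of the acid, and the ester of any minor enantiomer of the core is now a separable diastereomer.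

Step 11
Reactants: 20 (5S,6S,9R,10R)-6α-[(R)-2-methylbutanoyloxy]-14,15,16-trinorlabda-7,12-dien-17-al; 21 α-methylene-γ-butyrolactone
Product: 22 (5S,6S,9R,10R,12E)-6α-[(R)-2-methylbutanoyloxy]-17-oxolabda-7,12-dien-16,15-olide
Conditions: second-generation Hoveyda–Grubbs catalyst (5 mol%), 2,6-dichloro-1,4-benzoquinone (10 mol%), CH2Cl2, 40 °C
Reagents that add atoms: α-methylene-γ-butyrolactone, C=C1CCOC1=O
Why: Olefin cross-metathesis: the unhindered terminal alkene couples with the 1,1-disubstituted acrylate-type alkene of 21 to give the more stable E-alkylidene lactone, the benzoquinone suppresses ruthenium hydride isomerisation of 21, and the trisubstituted enal alkene is inert.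

Step 12
Reactants: 22 (5S,6S,9R,10R,12E)-6α-[(R)-2-methylbutanoyloxy]-17-oxolabda-7,12-dien-16,15-olide
Product: 23 (5S,6S,9R,10R)-6α-[(R)-2-methylbutanoyloxy]-17-oxolabda-7,13-dien-16,15-olide
Conditions: RhCl3·3H2O (10 mol%), EtOH, 78 °C
Reagents that add atoms: none
Why: Transition-metal hydride alkene isomerisation: reversible addition and elimination of a rhodium hydride moves the exocyclic double bond into the lactone ring, where the endocyclic butenolide is the thermodynamic sink.

Step 13
Reactants: 23 (5S,6S,9R,10R)-6α-[(R)-2-methylbutanoyloxy]-17-oxolabda-7,13-dien-16,15-olide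
Product: 24 (5S,6S,9R,10R)-6α-[(R)-2-methylbutanoyloxy]labda-7,13-dien-16,15-olid-17-oic acid (target)
Conditions: NaClO2, NaH2PO4, 2-methyl-2-butene, t-BuOH/H2O, 25 °C
Reagents that add atoms: sodium chlorite, [Na+].[O-]Cl=O
Why: Pinnick oxidation: chlorous acid adds to the aldehyde and fragments to the acid, the scavenger removes HOCl, and the esters, the butenolide and all stereocentres are untouched.

Compound list
1 | 2,2,6-trimethylcyclohexanone | CC1CCCC(C)(C)C1=O | starting material
2 | allyl chloroformate | C=CCOC(=O)Cl | starting material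
3 | allyl 2,6,6-trimethylcyclohex-1-en-1-yl carbonate | C=CCOC(=O)OC1=C(C)CCCC1(C)C | intermediate
4 | (R)-2-allyl-2,6,6-trimethylcyclohexan-1-one | C=CC[C@@]1(C)CCCC(C)(C)C1=O | intermediate
5 | (R)-2,2,6-trimethyl-6-(2-oxopropyl)cyclohexan-1-one | CC(=O)C[C@@]1(C)CCCC(C)(C)C1=O | intermediate
6 | (R)-4,4,7a-trimethyl-1,4,5,6,7,7a-hexahydro-2H-inden-2-one | O=C1C[C@@]2(C)CCCC(C)(C)C2=C1 | intermediate
7 | dibromomethane | BrCBr | starting material
8 | (7aR)-2-(dibromomethyl)-4,4,7a-trimethyl-2,4,5,6,7,7a-hexahydro-1H-inden-2-ol, both carbinol epimers | OC1(C(Br)Br)C[C@@]2(C)CCCC(C)(C)C2=C1 | intermediate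
9 | β-oxido carbenoid (lithium alkoxide of 8 with one Br exchanged for Li) | [Li]OC1(C([Li])Br)C[C@@]2(C)CCCC(C)(C)C2=C1 | intermediate
10 | lithium dienolate of the ring-enlarged ketone | [Li]OC1=CC=C2C(C)(C)CCC[C@]2(C)C1 | intermediate
11 | (R)-5,5,8a-trimethyl-3,5,6,7,8,8a-hexahydronaphthalen-2(1H)-one | O=C1C[C@@]2(C)CCCC(C)(C)C2=CC1 | intermediate
12 | (4aS,8aR)-5,5,8a-trimethyl-4a,5,6,7,8,8a-hexahydronaphthalen-2(1H)-one | O=C1C[C@@]2(C)CCCC(C)(C)[C@@H]2C=C1 | intermediate
13 | allyl bromide | C=CCBr | starting material
14 | (1S,4aS,8aS)-1-allyl-5,5,8a-trimethyl-4a,5,6,7,8,8a-hexahydronaphthalen-2(1H)-one (9α-allyl epimer) | O=C1[C@@H](CC=C)[C@@]2(C)CCCC(C)(C)[C@@H]2C=C1 | intermediate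
15 | (1R,4aS,8aS)-1-allyl-5,5,8a-trimethyl-4a,5,6,7,8,8a-hexahydronaphthalen-2(1H)-one (9β-allyl) | O=C1[C@H](CC=C)[C@@]2(C)CCCC(C)(C)[C@@H]2C=C1 | intermediate
16 | (methoxymethyl)triphenylphosphonium chloride | COC[P+](c1ccccc1)(c1ccccc1)c1ccccc1.[Cl-] | starting material
17 | 17-methoxy-14,15,16-trinorlabda-6,8(17),12-triene, both enol ether geometries | COC=C1[C@H](CC=C)[C@@]2(C)CCCC(C)(C)[C@@H]2C=C1 | intermediate
18 | (5S,6S,9R,10R)-6α-hydroxy-14,15,16-trinorlabda-7,12-dien-17-al | O[C@H]1C=C(C=O)[C@H](CC=C)[C@@]2(C)CCCC(C)(C)[C@H]12 | intermediate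
19 | (R)-2-methylbutanoic acid | CC[C@@H](C)C(=O)O | starting material
20 | (5S,6S,9R,10R)-6α-[(R)-2-methylbutanoyloxy]-14,15,16-trinorlabda-7,12-dien-17-al | CC[C@@H](C)C(=O)O[C@H]1C=C(C=O)[C@H](CC=C)[C@@]2(C)CCCC(C)(C)[C@H]12 | intermediate
21 | α-methylene-γ-butyrolactone | C=C1CCOC1=O | starting material
22 | (12E)-6α-[(R)-2-methylbutanoyloxy]-17-oxolabda-7,12-dien-16,15-olide | CC[C@@H](C)C(=O)O[C@H]1C=C(C=O)[C@H](C/C=C3\CCOC3=O)[C@@]2(C)CCCC(C)(C)[C@H]12 | intermediate
23 | 6α-[(R)-2-methylbutanoyloxy]-17-oxolabda-7,13-dien-16,15-olide | CC[C@@H](C)C(=O)O[C@H]1C=C(C=O)[C@H](CCC3=CCOC3=O)[C@@]2(C)CCCC(C)(C)[C@H]12 | intermediate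
24 | 6α-[(R)-2-methylbutanoyloxy]labda-7,13-dien-16,15-olid-17-oic acid | CC[C@@H](C)C(=O)O[C@H]1C=C(C(=O)O)[C@H](CCC2=CCOC2=O)[C@@]2(C)CCCC(C)(C)[C@H]12 | target

Total step count: 13. Longest linear sequence: 13 steps (1 to 24).

Steps most likely to fail

Step 6 (key step). C9 may migrate in competition with C6. The carbenoid may decompose before the shift. The double bond may move only partly into conjugation, with poor trans/cis control at C5.

Step 8. The basic ylide may enolise the hindered ketone, or olefination may run through the deconjugated isomer of the enone. The fallback sets out from 15 and comes back at 20. The smaller ylide Ph3P=CH2 gives the exocyclic diene F1. mCPBA epoxidises its 1,1-disubstituted C8=C17 bond from the α face to the vinyl oxirane F2. Pd(PPh3)4 with acid 19 opens F2 in the 1,4 sense; ionisation by zerovalent palladium and attack of the carboxylate each go with inversion, so the ester arrives at C6 on the α face of the departing oxygen and gives the hydroxy ester F3. MnO2 oxidises the allylic alcohol of F3 to 20.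

Step 9. Facial selectivity at C6 may be poor, or the peracid may attack the enol ether carbon C8 instead of the diene terminus. The fallback sets out from 17 and comes back at 18. Mild hydrolysis (oxalic acid on wet silica gel) with kinetic protonation at C8 gives the β,γ-unsaturated aldehyde F4. mCPBA epoxidises its isolated C6=C7 bond in a concerted way from the open α face to give the epoxy aldehyde F5. DBU removes the C8 proton and opens the epoxide by E1cB elimination to give 18 with the 6α-hydroxy group.

Further compounds
F1 | step 8 | 14,15,16-trinorlabda-6,8(17),12-triene | C=C1[C@H](CC=C)[C@@]2(C)CCCC(C)(C)[C@@H]2C=C1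
F2 | step 8 | 8α,17-epoxy-14,15,16-trinorlabda-6,12-diene | O1C[C@@]12[C@H](CC=C)[C@@]3(C)CCCC(C)(C)[C@@H]3C=C2
F3 | step 8 | 6α-[(R)-2-methylbutanoyloxy]-14,15,16-trinorlabda-7,12-dien-17-ol | CC[C@@H](C)C(=O)O[C@H]1C=C(CO)[C@H](CC=C)[C@@]2(C)CCCC(C)(C)[C@H]12
F4 | step 9 | 14,15,16-trinorlabda-6,12-dien-17-al (C8 epimers) | O=CC1[C@H](CC=C)[C@@]2(C)CCCC(C)(C)[C@@H]2C=C1
F5 | step 9 | 6α,7α-epoxy-14,15,16-trinorlabd-12-en-17-al (C8 epimers) | O=CC1[C@H](CC=C)[C@@]2(C)CCCC(C)(C)[C@@H]2[C@H]3O[C@@H]13
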